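The α-methylene lactone is disconnected at C11–C12 and C6–C7 (germacranolide numbering: ring C1–C10, lactone carbons C11–C13, lactone oxygen on C6). The key step is a nickel-mediated three-component coupling: carbon dioxide (C12) bonds to the central carbon of a terminal allene (C7=C11=C13) that already carries the C8/C9 diol, and the resulting 2-carboxylatoallylnickel attacks a (Z)-enal (C6) through C7. It exploits the C13=C11(C12)–C7–C6–O array of the five-membered lactone ring, which maps onto allene, CO2 and aldehyde. Invertive lactonization, asymmetric chloroallylboration (cis-epoxide) and ring-closing metathesis at C1=C10 of the ten-membered ring finish the skeleton.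

Key step: step 9

Remark: the acyl residue is read as (2S,3R)-2,3-dimethyloxirane-2-carboxylate (methyl groups cis, the epoxide of tiglic acid) and both ring alkenes as cis within the ring (C4=C5 Z, C1=C10 E by CIP); C14 is the ester carbon on C10, C15 the methyl on C4, and these target locants are used for all intermediates.

Remark: step 9 is expected, from the geometry of the allylnickel intermediate, to give the 6,7-syn acid; step 10 is chosen accordingly (closure with inversion at C6).

Step 1
Reactants: 1 3-(triisopropylsilyl)prop-2-ynal; 2 3-(methoxymethoxy)prop-1-ene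
Product: 4 (3S,4S)-4-(methoxymethoxy)-1-(triisopropylsilyl)hex-5-en-1-yn-3-ol, via allylborane 3 (not isolated)
Conditions: 2, s-BuLi, THF, −78 °C; (+)-Ipc2BOMe [from (−)-α-pinene]; BF3·OEt2; then 1, −78 °C; NaOH, H2O2
Reagents that add atoms: none
Why: Asymmetric γ-alkoxyallylboration through a chair transition state; the Z-configured allylborane should give the syn C9-OH/C8-OMOM pair, and the isopinocampheyl groups from (−)-α-pinene should direct attack to the Re face of the ynal (9S, hence 8S).

Step 2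
Reactants: 4 (3S,4S)-4-(methoxymethoxy)-1-(triisopropylsilyl)hex-5-en-1-yn-3-ol
Product: 5 (3S,4S)-3-(tert-butyldimethylsilyloxy)-4-(methoxymethoxy)-1-(triisopropylsilyl)hex-5-en-1-yne
Conditions: TBSOTf, 2,6-lutidine, CH2Cl2, −78 to 0 °C
Reagents that add atoms: tert-butyldimethylsilyl trifluoromethanesulfonate, CC(C)(C)[Si](C)(C)OS(=O)(=O)C(F)(F)F
Why: Silyl ether formation at the hindered propargylic C9 hydroxyl, which differentiates O9 (fluoride-labile, kept to the end) from O8 (MOM, to be acylated).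

Step 3
Reactants: 5 (3S,4S)-3-(tert-butyldimethylsilyloxy)-4-(methoxymethoxy)-1-(triisopropylsilyl)hex-5-en-1-yne
Product: 6 (3S,4S)-3-(tert-butyldimethylsilyloxy)-4-(2,2-dibromocyclopropyl)-4-(methoxymethoxy)-1-(triisopropylsilyl)but-1-yne (both epimers at the cyclopropane CH)
Conditions: CHBr3, 50% aq. NaOH, BnEt3NCl (cat.), CH2Cl2, 0 to 23 °C
Reagents that add atoms: bromoform, BrC(Br)Br
Why: Phase-transfer dibromocarbene cyclopropanation of the terminal alkene; the hindered silyl alkyne, the acetal and the silyl ether are stable to the basic medium, and the new stereocentre is lost in step 4.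

Step 4
Reactants: 6 (3S,4S)-3-(tert-butyldimethylsilyloxy)-4-(2,2-dibromocyclopropyl)-4-(methoxymethoxy)-1-(triisopropylsilyl)but-1-yne
Product: 7 (3S,4S)-3-(tert-butyldimethylsilyloxy)-4-(methoxymethoxy)-1-(triisopropylsilyl)hepta-5,6-dien-1-yne (fragment A)
Conditions: MeLi, Et2O, −78 to −30 °C
Reagents that add atoms: none
Why: Doering–Moore–Skattebøl allene synthesis: bromine–lithium exchange gives a cyclopropylidene carbenoid that opens to the terminal allene (C7=C11=C13) without touching C8 or C9.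

Step 5
Reactants: 8 1-methoxy-4-[(prop-2-yn-1-yloxy)methyl]benzene
Product: 10 methyl 4-[(4-methoxybenzyl)oxy]but-2-ynoate, via lithium acetylide 9 (not isolated)
Conditions: n-BuLi, THF, −78 °C; ClCO2Me, −78 to 0 °C
Reagents that add atoms: methyl chloroformate, COC(=O)Cl
Why: Acylation of a lithium acetylide with a chloroformate, a standard route to ynoates.

Step 6
Reactants: 10 methyl 4-[(4-methoxybenzyl)oxy]but-2-ynoate
Product: 12 methyl (Z)-4-[(4-methoxybenzyl)oxy]-3-methylbut-2-enoate, via alkenylcuprate 11 (not isolated)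
Conditions: Me2CuLi (CuI, 2 MeLi), THF, −78 °C; MeOH, −78 °C
Reagents that add atoms: methyllithium, [Li]C; CuI, [Cu]I; lithium dimethylcuprate (made in the flask from these two), [Li+].C[Cu-]C
Why: syn-Carbocupration of the ynoate followed by protonation at low temperature with retention places CH2OPMB (C3) cis to the ester carbon (C6), which sets the Z geometry of C4=C5 and installs C15.

Step 7
Reactants: 12 methyl (Z)-4-[(4-methoxybenzyl)oxy]-3-methylbut-2-enoate
Product: 13 (Z)-4-[(4-methoxybenzyl)oxy]-3-methylbut-2-en-1-ol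
Conditions: DIBAL-H (2.2 equiv), CH2Cl2, −78 °C; Rochelle salt
Reagents that add atoms: none
Why: 1,2-Reduction of the enoate to the allylic alcohol by DIBAL-H without isomerization of the trisubstituted alkene.

Step 8
Reactants: 13 (Z)-4-[(4-methoxybenzyl)oxy]-3-methylbut-2-en-1-ol
Product: 14 (Z)-4-[(4-methoxybenzyl)oxy]-3-methylbut-2-enal (fragment B)
Conditions: MnO2, CH2Cl2, 23 °C
Reagents that add atoms: none
Why: Allylic oxidation with MnO2 under neutral conditions, which should keep the Z geometry of the β,β-disubstituted enal; 14 is used at once.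

Step 9
Reactants: 7 (3S,4S)-3-(tert-butyldimethylsilyloxy)-4-(methoxymethoxy)-1-(triisopropylsilyl)hepta-5,6-dien-1-yne; 14 (Z)-4-[(4-methoxybenzyl)oxy]-3-methylbut-2-enal
Product: 17 (3S,4S,5S)-5-(tert-butyldimethylsilyloxy)-3-[(1S,2Z)-1-hydroxy-4-(4-methoxybenzyloxy)-3-methylbut-2-en-1-yl]-4-(methoxymethoxy)-2-methylidene-7-(triisopropylsilyl)hept-6-ynoic acid (6S,7S,8S,9S in target locants), via oxanickelacycle 15 (not isolated), via nickel alkoxide carboxylate 16 (not isolated)
Conditions: Ni(cod)2 (1.1 equiv), DBU (2.2 equiv), CO2 (1 atm), THF, 0 °C; then 14, 0 to 23 °C; cold 0.5 M HCl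
Reagents that add atoms: carbon dioxide, O=C=O
Why: Zerovalent nickel and CO2 undergo oxidative cyclization across the terminal C11=C13 bond of allene 7 on the face anti to C8 (C11–C12 bond, nickel on C13), giving the DBU-ligated oxanickelacycle 15, an allylnickel in which C8 is cis to the CH2–Ni carbon; the aldehyde then inserts through a closed six-membered chair transition state with SE2' attack by C7 (C6–C7 bond) to give 16, which is protonated on work-up. The closest known reaction type is the nickel-mediated sequential addition of CO2 and an aldehyde to a terminal allene (allylnickel carbonyl addition). No ring of the target is closed in this step: the five-membered metallacycle is transient, and the lactone ring is closed in step 10 (5-exo-tet). C6: the Z-type allyl geometry puts C8 axial and the enal residue equatorial in the chair, which should give the 6,7-syn (6S) acid, corrected by inversion in step 10. C7: allylic 1,3-strain with C13 holds H8 in the allyl plane and the aldehyde approaches anti to the bulky C9 branch with the MOM ether outside, which should give the required 7,8 relationship. The step needs attack through C7 and not C13 (nickel sits on the unsubstituted terminus), 1,2-addition to the enal (normal for allylmetal reagents), and chemoselectivity for the allene (the triisopropylsilyl alkyne is too hindered to bind nickel).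

Step 10
Reactants: 17 the 6S hydroxy acid of step 9
Product: 18 (4S,5R)-4-[(1S,2S)-2-(tert-butyldimethylsilyloxy)-1-(methoxymethoxy)-4-(triisopropylsilyl)but-3-yn-1-yl]-5-[(Z)-3-(4-methoxybenzyloxy)-2-methylprop-1-en-1-yl]-3-methylidenedihydrofuran-2(3H)-one (6R,7S,8S,9S)
Conditions: PPh3, DIAD, THF, 0 to 23 °C
Reagents that add atoms: none
Why: Mitsunobu lactonization: the C6 oxyphosphonium ion is displaced by the internal carboxylate (5-exo-tet) with inversion, so the 6S alcohol becomes the 6R oxygen of the trans-fused (H6/H7 trans) α-methylene lactone.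

Step 11
Reactants: 18 the trans-lactone of step 10
Product: 20 (4R,5R)-4-[(1S,2S)-2-(tert-butyldimethylsilyloxy)-1-hydroxy-4-(triisopropylsilyl)but-3-yn-1-yl]-5-[(Z)-3-(4-methoxybenzyloxy)-2-methylprop-1-en-1-yl]-3-methylidenedihydrofuran-2(3H)-one (free C8-OH; spatial arrangement unchanged, the C7 descriptor changes by CIP priority only), via bipyridinium salt 19 (not isolated)
Conditions: TMSOTf, 2,2'-bipyridyl, CH2Cl2, 0 °C; then H2O
Reagents that add atoms: none
Why: Mild non-protic cleavage of the methoxymethyl ether through an N-(alkoxymethyl)pyridinium salt that water hydrolyses, conditions under which the silyl ether, silyl alkyne, PMB ether and methylene lactone should survive.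

Step 12
Reactants: 21 (E)-2-methylbut-2-en-1-ol
Product: 22 [(2R,3R)-2,3-dimethyloxiran-2-yl]methanol
Conditions: Ti(OiPr)4 (10 mol%), D-(−)-diethyl tartrate (12 mol%), t-BuOOH, 4 Å sieves, CH2Cl2, −20 °C
Reagents that add atoms: tert-butyl hydroperoxide, CC(C)(C)OO
Why: Sharpless asymmetric epoxidation; with the D-(−)-tartrate the oxygen is delivered to the face that gives the (2R,3R)-epoxy alcohol, and the E alkene fixes the cis relationship of the two methyl groups.

Step 13
Reactants: 22 [(2R,3R)-2,3-dimethyloxiran-2-yl]methanol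
Product: 23 (2S,3R)-2,3-dimethyloxirane-2-carboxylic acid
Conditions: RuCl3 (2 mol%), NaIO4, CCl4/MeCN/H2O, 23 °C
Reagents that add atoms: water, O
Why: Ruthenium tetroxide oxidation of the primary alcohol to the acid via the aldehyde hydrate; the fully substituted epoxide is not affected (the C2 descriptor changes only through CIP priorities).

Step 14
Reactants: 20 the C8 alcohol of step 11; 23 (2S,3R)-2,3-dimethyloxirane-2-carboxylic acid
Product: 25 C8 (2S,3R)-2,3-dimethyloxirane-2-carboxylate of 20 (6R,7S,8S,9S), via mixed anhydride 24 (not isolated)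
Conditions: 23, 2,4,6-trichlorobenzoyl chloride, Et3N, THF, 23 °C; then 20, DMAP, toluene, 40 °C
Reagents that add atoms: none
Why: Yamaguchi esterification, suited to a hindered secondary alcohol and an α-quaternary acid that has no epimerizable α-hydrogen; O9 is silylated, so only O8 is acylated.

Step 15
Reactants: 25 the C8 ester of step 14
Product: 27 terminal alkyne (C10≡C1–H) corresponding to 25, via silver acetylide 26 (not isolated)
Conditions: AgF (1.5 equiv), MeCN, 23 °C, dark; then 1 M HCl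
Reagents that add atoms: none
Why: Silver fluoride removes the triisopropylsilyl group from the alkyne carbon selectively, because silver activates the triple bond, and leaves the silyl ether, the esters and the lactone untouched.

Step 16
Reactants: 27 the terminal alkyne of step 15
Product: 28 methyl 2-substituted acrylate: C10 carries =CH2 and CO2CH3 (C14), C9 keeps OTBS (6R,7S,8S,9S)
Conditions: Pd(OAc)2 (5 mol%), 2-(diphenylphosphino)pyridine, MsOH, CO (20 bar), MeOH, CH2Cl2, 40 °C
Reagents that add atoms: carbon monoxide, [C-]#[O+]; methanol, CO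
Why: Palladium-catalysed Markovnikov hydromethoxycarbonylation of a terminal alkyne; the pyridylphosphine relays the proton to the terminal carbon, so the ester enters at the internal carbon C10, and alkenes do not react under these conditions.

Step 17
Reactants: 28 the acrylate of step 16
Product: 29 primary (Z)-allylic alcohol (C3-OH) corresponding to 28
Conditions: DDQ, CH2Cl2/pH 7 buffer, 0 °C
Reagents that add atoms: none
Why: Oxidative cleavage of the p-methoxybenzyl ether by hydride abstraction at the electron-rich benzylic position under buffered, non-acidic conditions.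

Step 18
Reactants: 29 the allylic alcohol of step 17
Product: 30 (Z)-2-methyl enal (C3 aldehyde) corresponding to 29
Conditions: Dess–Martin periodinane, NaHCO3, CH2Cl2, 0 °C
Reagents that add atoms: none
Why: Buffered Dess–Martin oxidation of the primary allylic alcohol; the isomerization-prone Z enal is not purified and is used directly in step 19.

Step 19
Reactants: 30 the Z enal of step 18; 31 3-chloroprop-1-ene
Product: 34 cis-vinyl epoxide (2S,3R; C1=CH2 on C2) with the C10 acrylate, C9-OTBS, C8 ester and trans-lactone (6R,7S,8S,9S), via chloroallylborane 32 (not isolated), via chlorohydrin 33 (not isolated)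
Conditions: 31, LiN(c-C6H11)2, (−)-Ipc2BOMe [from (+)-α-pinene], Et2O, −95 °C; BF3·OEt2; then 30, −95 °C; 8-hydroxyquinoline, MeOH; then DBU, CH2Cl2, 0 to 23 °C
Reagents that add atoms: none
Why: Asymmetric (Z)-γ-chloroallylboration through a chair transition state should give the syn chlorohydrin (Si-face attack set by the isopinocampheyl groups from (+)-α-pinene, 3R), and DBU then closes the epoxide with inversion at C2, so syn becomes cis (2S,3R).

Step 20
Reactants: 34 the vinyl epoxide of step 19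
Product: 35 O9-tert-butyldimethylsilyl ether of the target (ten-membered ring closed, C1=C10 E by CIP)
Conditions: second-generation Hoveyda–Grubbs catalyst, RuCl2(H2IMes)(=CH-C6H4-2-OiPr) (15 mol%), CH2Cl2 (1 mM), 40 °C
Reagents that add atoms: none
Why: Ring-closing metathesis that starts at the monosubstituted vinyl epoxide and closes onto the 1,1-disubstituted acrylate; the Z alkene and the cis-epoxide pre-fold the chain, and the ring-cis trisubstituted enoate (C2 trans to CO2CH3) is the geometry a ten-membered ring imposes.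

Step 21
Reactants: 35 the silyl ether of step 20
Product: 36 target, CNP0291485.6
Conditions: TBAF, AcOH (1:1), THF, 0 to 23 °C
Reagents that add atoms: none
Why: Buffered fluoride desilylation frees the C9 hydroxyl without acid, which spares the divinyl epoxide, and without strong base, which limits acyl migration from O8 and attack on the methylene lactone.

Compound list
1 | 3-(triisopropylsilyl)prop-2-ynal | O=CC#C[Si](C(C)C)(C(C)C)C(C)C | starting material
2 | 3-(methoxymethoxy)prop-1-ene (allyl methoxymethyl ether) | C=CCOCOC | starting material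
3 | [(Z)-3-(methoxymethoxy)prop-2-en-1-yl]diisopinocampheylborane (Ipc from (−)-α-pinene) | COCO/C=C\CB([C@H]1C[C@H]2C[C@@H]([C@@H]1C)C2(C)C)[C@H]1C[C@H]2C[C@@H]([C@@H]1C)C2(C)C | intermediate
4 | (3S,4S)-4-(methoxymethoxy)-1-(triisopropylsilyl)hex-5-en-1-yn-3-ol | CC(C)[Si](C(C)C)(C(C)C)C#C[C@H](O)[C@@H](OCOC)C=C | intermediate
5 | (3S,4S)-3-(tert-butyldimethylsilyloxy)-4-(methoxymethoxy)-1-(triisopropylsilyl)hex-5-en-1-yne | CC(C)[Si](C(C)C)(C(C)C)C#C[C@H](O[Si](C)(C)C(C)(C)C)[C@@H](OCOC)C=C | intermediate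
6 | (3S,4S)-3-(tert-butyldimethylsilyloxy)-4-(2,2-dibromocyclopropyl)-4-(methoxymethoxy)-1-(triisopropylsilyl)but-1-yne (epimers at the cyclopropane CH) | CC(C)[Si](C(C)C)(C(C)C)C#C[C@H](O[Si](C)(C)C(C)(C)C)[C@@H](OCOC)C1CC1(Br)Br | intermediate
7 | (3S,4S)-3-(tert-butyldimethylsilyloxy)-4-(methoxymethoxy)-1-(triisopropylsilyl)hepta-5,6-dien-1-yne (fragment A) | CC(C)[Si](C(C)C)(C(C)C)C#C[C@H](O[Si](C)(C)C(C)(C)C)[C@@H](OCOC)C=C=C | intermediate
8 | 1-methoxy-4-[(prop-2-yn-1-yloxy)methyl]benzene | C#CCOCc1ccc(OC)cc1 | starting material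
9 | lithium acetylide of 8 | [Li]C#CCOCc1ccc(OC)cc1 | intermediate
10 | methyl 4-[(4-methoxybenzyl)oxy]but-2-ynoate | COC(=O)C#CCOCc1ccc(OC)cc1 | intermediate
11 | lithium [(E)-1-(methoxycarbonyl)-3-(4-methoxybenzyloxy)-2-methylprop-1-en-1-yl](methyl)cuprate | [Li+].COC(=O)/C([Cu-]C)=C(/C)COCc1ccc(OC)cc1 | intermediate
12 | methyl (Z)-4-[(4-methoxybenzyl)oxy]-3-methylbut-2-enoate | COC(=O)/C=C(/C)COCc1ccc(OC)cc1 | intermediate
13 | (Z)-4-[(4-methoxybenzyl)oxy]-3-methylbut-2-en-1-ol | OC/C=C(/C)COCc1ccc(OC)cc1 | intermediate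
14 | (Z)-4-[(4-methoxybenzyl)oxy]-3-methylbut-2-enal (fragment B) | O=C/C=C(/C)COCc1ccc(OC)cc1 | intermediate
15 | five-membered oxanickelacycle from 7 and CO2 (nickel on C13 and on the carboxylate oxygen, C8 cis to C13; DBU ligands not drawn) | O=C1O[Ni]C/C1=C\[C@H](OCOC)[C@@H](O[Si](C)(C)C(C)(C)C)C#C[Si](C(C)C)(C(C)C)C(C)C | intermediate
16 | nickel alkoxide carboxylate after aldehyde insertion (drawn as the seven-membered chelate; DBU ligands not drawn) | C=C1C(=O)O[Ni]O[C@@H](/C=C(/C)COCc2ccc(OC)cc2)[C@H]1[C@H](OCOC)[C@@H](O[Si](C)(C)C(C)(C)C)C#C[Si](C(C)C)(C(C)C)C(C)C | intermediate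
17 | (3S,4S,5S)-5-(tert-butyldimethylsilyloxy)-3-[(1S,2Z)-1-hydroxy-4-(4-methoxybenzyloxy)-3-methylbut-2-en-1-yl]-4-(methoxymethoxy)-2-methylidene-7-(triisopropylsilyl)hept-6-ynoic acid (6S,7S,8S,9S) | C=C(C(=O)O)[C@@H]([C@@H](O)/C=C(/C)COCc1ccc(OC)cc1)[C@H](OCOC)[C@@H](O[Si](C)(C)C(C)(C)C)C#C[Si](C(C)C)(C(C)C)C(C)C | intermediate
18 | (4S,5R)-4-[(1S,2S)-2-(tert-butyldimethylsilyloxy)-1-(methoxymethoxy)-4-(triisopropylsilyl)but-3-yn-1-yl]-5-[(Z)-3-(4-methoxybenzyloxy)-2-methylprop-1-en-1-yl]-3-methylidenedihydrofuran-2(3H)-one (6R,7S,8S,9S) | C=C1C(=O)O[C@H](/C=C(/C)COCc2ccc(OC)cc2)[C@H]1[C@H](OCOC)[C@@H](O[Si](C)(C)C(C)(C)C)C#C[Si](C(C)C)(C(C)C)C(C)C | intermediate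
19 | 1-(alkoxymethyl)-2,2'-bipyridin-1-ium triflate of the C8 oxygen of 18 | C=C1C(=O)O[C@H](/C=C(/C)COCc2ccc(OC)cc2)[C@H]1[C@H](OC[n+]2ccccc2-c2ccccn2)[C@@H](O[Si](C)(C)C(C)(C)C)C#C[Si](C(C)C)(C(C)C)C(C)C.[O-]S(=O)(=O)C(F)(F)F | intermediate
20 | (4R,5R)-4-[(1S,2S)-2-(tert-butyldimethylsilyloxy)-1-hydroxy-4-(triisopropylsilyl)but-3-yn-1-yl]-5-[(Z)-3-(4-methoxybenzyloxy)-2-methylprop-1-en-1-yl]-3-methylidenedihydrofuran-2(3H)-one (C8 alcohol) | C=C1C(=O)O[C@H](/C=C(/C)COCc2ccc(OC)cc2)[C@H]1[C@H](O)[C@@H](O[Si](C)(C)C(C)(C)C)C#C[Si](C(C)C)(C(C)C)C(C)C | intermediate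
21 | (E)-2-methylbut-2-en-1-ol | C/C=C(\C)CO | starting material
22 | [(2R,3R)-2,3-dimethyloxiran-2-yl]methanol | OC[C@@]1(C)O[C@@H]1C | intermediate
23 | (2S,3R)-2,3-dimethyloxirane-2-carboxylic acid | OC(=O)[C@@]1(C)O[C@@H]1C | intermediate
24 | (2S,3R)-2,3-dimethyloxirane-2-carboxylic 2,4,6-trichlorobenzoic anhydride | O=C(OC(=O)c1c(Cl)cc(Cl)cc1Cl)[C@@]1(C)O[C@@H]1C | intermediate
25 | C8 (2S,3R)-2,3-dimethyloxirane-2-carboxylate of 20 (6R,7S,8S,9S) | C=C1C(=O)O[C@H](/C=C(/C)COCc2ccc(OC)cc2)[C@H]1[C@H](OC(=O)[C@@]2(C)O[C@@H]2C)[C@@H](O[Si](C)(C)C(C)(C)C)C#C[Si](C(C)C)(C(C)C)C(C)C | intermediate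
26 | silver acetylide of 27 | C=C1C(=O)O[C@H](/C=C(/C)COCc2ccc(OC)cc2)[C@H]1[C@H](OC(=O)[C@@]2(C)O[C@@H]2C)[C@@H](O[Si](C)(C)C(C)(C)C)C#C[Ag] | intermediate
27 | terminal alkyne: 25 without the triisopropylsilyl group | C=C1C(=O)O[C@H](/C=C(/C)COCc2ccc(OC)cc2)[C@H]1[C@H](OC(=O)[C@@]2(C)O[C@@H]2C)[C@@H](O[Si](C)(C)C(C)(C)C)C#C | intermediate
28 | methyl acrylate at C10 (C10(=CH2)CO2CH3), C9-OTBS, C8 ester, trans-lactone, C3-OPMB (6R,7S,8S,9S) | C=C1C(=O)O[C@H](/C=C(/C)COCc2ccc(OC)cc2)[C@H]1[C@H](OC(=O)[C@@]2(C)O[C@@H]2C)[C@@H](O[Si](C)(C)C(C)(C)C)C(=C)C(=O)OC | intermediate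
29 | C3 primary (Z)-allylic alcohol corresponding to 28 | C=C1C(=O)O[C@H](/C=C(/C)CO)[C@H]1[C@H](OC(=O)[C@@]2(C)O[C@@H]2C)[C@@H](O[Si](C)(C)C(C)(C)C)C(=C)C(=O)OC | intermediate
30 | C3 (Z)-2-methyl enal corresponding to 29 | C=C1C(=O)O[C@H](/C=C(/C)C=O)[C@H]1[C@H](OC(=O)[C@@]2(C)O[C@@H]2C)[C@@H](O[Si](C)(C)C(C)(C)C)C(=C)C(=O)OC | intermediate
31 | 3-chloroprop-1-ene (allyl chloride) | C=CCCl | starting material
32 | [(Z)-3-chloroprop-2-en-1-yl]diisopinocampheylborane (Ipc from (+)-α-pinene) | Cl/C=C\CB([C@@H]1C[C@@H]2C[C@H]([C@H]1C)C2(C)C)[C@@H]1C[C@@H]2C[C@H]([C@H]1C)C2(C)C | intermediate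
33 | syn chlorohydrin (2R,3R): C3-OH, C2-Cl, C1=CH2, otherwise as 30 | C=C1C(=O)O[C@H](/C=C(/C)[C@@H](O)[C@H](Cl)C=C)[C@H]1[C@H](OC(=O)[C@@]2(C)O[C@@H]2C)[C@@H](O[Si](C)(C)C(C)(C)C)C(=C)C(=O)OC | intermediate
34 | cis-vinyl epoxide (2S,3R) with C10 acrylate, C9-OTBS, C8 ester and trans-lactone (6R,7S,8S,9S) | C=C1C(=O)O[C@H](/C=C(/C)[C@H]2O[C@H]2C=C)[C@H]1[C@H](OC(=O)[C@@]2(C)O[C@@H]2C)[C@@H](O[Si](C)(C)C(C)(C)C)C(=C)C(=O)OC | intermediate
35 | O9-tert-butyldimethylsilyl ether of the target | C=C1C(=O)O[C@@H]2/C=C(/C)[C@H]3O[C@H]3/C=C(/C(=O)OC)[C@H](O[Si](C)(C)C(C)(C)C)[C@@H](OC(=O)[C@@]3(C)O[C@@H]3C)[C@@H]12 | intermediate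
36 | CNP0291485.6 (2S,3R,6R,7S,8S,9S in target locants; acyl group 2S,3R) | C=C1C(=O)O[C@@H]2/C=C(/C)[C@H]3O[C@H]3/C=C(/C(=O)OC)[C@H](O)[C@@H](OC(=O)[C@@]3(C)O[C@@H]3C)[C@@H]12 | target

Total step count: 21. Longest linear sequence: 15 steps (steps 1–4, 9–11 and 14–21; steps 5–8 and 12–13 run in parallel).

Steps most likely to fail

Step 9 (nickel-mediated coupling). The allylnickel may attack through C13 and give the linear acid. It may also lose the C8 alkoxy group by β-elimination, the enal may lose its Z geometry under DBU, and facial control by C8 may be poor. Fallback with known chemistry, setting out from 5 and returning at 17: ozonolysis of the vinyl group of 5 (O3, CH2Cl2/MeOH, −78 °C; Me2S) should give (2R,3S)-3-(tert-butyldimethylsilyloxy)-2-(methoxymethoxy)-5-(triisopropylsilyl)pent-4-ynal F1. A Morita–Baylis–Hillman reaction with methyl acrylate (DABCO) should give the allylic alcohol methyl (4S,5S)-5-(tert-butyldimethylsilyloxy)-3-hydroxy-4-(methoxymethoxy)-2-methylidene-7-(triisopropylsilyl)hept-6-ynoate F2. NBS/Me2S should convert it with allylic transposition into methyl (2Z,4S,5S)-2-(bromomethyl)-5-(tert-butyldimethylsilyloxy)-4-(methoxymethoxy)-7-(triisopropylsilyl)hept-2-en-6-ynoate F3. Indium-mediated Barbier addition of F3 to aldehyde 14 (In, THF/H2O) should pass through the same Z-allylmetal chair and give the syn hydroxy ester, the methyl ester of 17, F4. Hydrolysis with LiOH (THF/H2O) then gives 17. This route forms C6–C7 but carries C12 in from the acrylate.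

Step 20 (ring-closing metathesis). The ruthenium carbene on C1 may close onto the lactone methylene instead (eight-membered ring), oligomerize, or stall at the hindered acrylate. Fallback, setting out from 34 and returning at 35: conjugate addition of dimethylamine (Me2NH, THF, 0 °C) to the more reactive exocyclic methylene of the lactone should give the C13-dimethylamino adduct of 34 F5, which removes the competing alkene. Ring-closing metathesis under the conditions of step 20 should then give the macrocyclic amine F6. Quaternization with MeI and elimination with aqueous NaHCO3 restores the methylene lactone and gives 35.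

Step 16 (hydromethoxycarbonylation). Markovnikov control may erode next to the bulky silyloxy centre, and the acidic methanol may cleave the silyl ether. Fallback, setting out from 27 and returning at 28: molybdenum-catalysed α-selective hydrostannation (Bu3SnH, Mo(CO)3(CNtBu)3, hydroquinone, THF, 55 °C) should give the 1,1-disubstituted vinylstannane F7. Iododestannylation (I2, CH2Cl2, 0 °C) gives the 2-iodoalkene F8. Methoxycarbonylation under basic conditions (PdCl2(PPh3)2, CO, MeOH, Et3N, DMF, 50 °C) then gives 28.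

Further compounds
F1 | step 9 | (2R,3S)-3-(tert-butyldimethylsilyloxy)-2-(methoxymethoxy)-5-(triisopropylsilyl)pent-4-ynal | O=C[C@H](OCOC)[C@@H](O[Si](C)(C)C(C)(C)C)C#C[Si](C(C)C)(C(C)C)C(C)C
F2 | step 9 | methyl (4S,5S)-5-(tert-butyldimethylsilyloxy)-3-hydroxy-4-(methoxymethoxy)-2-methylidene-7-(triisopropylsilyl)hept-6-ynoate (both C3 epimers) | C=C(C(=O)OC)C(O)[C@H](OCOC)[C@@H](O[Si](C)(C)C(C)(C)C)C#C[Si](C(C)C)(C(C)C)C(C)C
F3 | step 9 | methyl (2Z,4S,5S)-2-(bromomethyl)-5-(tert-butyldimethylsilyloxy)-4-(methoxymethoxy)-7-(triisopropylsilyl)hept-2-en-6-ynoate | COC(=O)/C(CBr)=C/[C@H](OCOC)[C@@H](O[Si](C)(C)C(C)(C)C)C#C[Si](C(C)C)(C(C)C)C(C)C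
F4 | step 9 | methyl ester of 17 | C=C(C(=O)OC)[C@@H]([C@@H](O)/C=C(/C)COCc1ccc(OC)cc1)[C@H](OCOC)[C@@H](O[Si](C)(C)C(C)(C)C)C#C[Si](C(C)C)(C(C)C)C(C)C
F5 | step 20 | C13-dimethylamino adduct of 34 (both C11 epimers) | CN(C)CC1C(=O)O[C@H](/C=C(/C)[C@H]2O[C@H]2C=C)[C@H]1[C@H](OC(=O)[C@@]2(C)O[C@@H]2C)[C@@H](O[Si](C)(C)C(C)(C)C)C(=C)C(=O)OC
F6 | step 20 | C13-dimethylamino adduct of 35 (both C11 epimers) | CN(C)CC1C(=O)O[C@@H]2/C=C(/C)[C@H]3O[C@H]3/C=C(/C(=O)OC)[C@H](O[Si](C)(C)C(C)(C)C)[C@@H](OC(=O)[C@@]3(C)O[C@@H]3C)[C@@H]12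
F7 | step 16 | 1-(tributylstannyl)vinyl compound at C10 corresponding to 27 | C=C1C(=O)O[C@H](/C=C(/C)COCc2ccc(OC)cc2)[C@H]1[C@H](OC(=O)[C@@]2(C)O[C@@H]2C)[C@@H](O[Si](C)(C)C(C)(C)C)C(=C)[Sn](CCCC)(CCCC)CCCC
F8 | step 16 | 1-iodovinyl compound at C10 corresponding to 27 | C=C1C(=O)O[C@H](/C=C(/C)COCc2ccc(OC)cc2)[C@H]1[C@H](OC(=O)[C@@]2(C)O[C@@H]2C)[C@@H](O[Si](C)(C)C(C)(C)C)C(=C)I
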